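**Strategy**

The cyclohexenone ring (C1 carbonyl, C2 =CH, C3 C–OMe, C4 ketal carbon, C5 CH2, C6 allyl-bearing CH) is closed last at the C2=C3 double bond of its vinylogous ester. C3 is carried as a methyl ester and C2 as an acyl-stabilised phosphorus ylide next to the C1 ketone, so an intramolecular Wittig olefination of the ester carbonyl forms the ring and leaves the ester methoxy group on C3, with no regiochemical question. The precursor is the acyclic chain C3–C4–C5–C6–C1: C4–C5 is made by Michael addition of an aryloxy(methoxy)acetate enolate to a chiral acrylimide, C6 is set by auxiliary-controlled allylation of the resulting enolate, and the imide then acylates Ph3P=CH2.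

Key step: step 7

Remark: the conjugate addition in step 6 is not expected to control the quaternary ketal carbon C4; the route relies on chromatographic separation of the two auxiliary-bearing diastereomers and carries only the 2R epimer forward.

**Route**

Step 1
Reactants: 1 3,4-dimethoxyphenol; 2 allyl bromide
Product: 3 4-(allyloxy)-1,2-dimethoxybenzene
Conditions: K2CO3, acetone, reflux
Reagents that add atoms: allyl bromide (2), C=CCBr
Why: Williamson ether synthesis, SN2 attack of the potassium phenoxide on the allylic bromide, should give the aryl allyl ether cleanly and creates no stereocentre.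

Step 2
Reactants: 3 4-(allyloxy)-1,2-dimethoxybenzene
Product: 4 2-allyl-4,5-dimethoxyphenol
Conditions: N,N-diethylaniline, 190 °C
Reagents that add atoms: none
Why: Aromatic Claisen rearrangement ([3,3]-sigmatropic shift, then tautomerisation) should move the allyl group to the free ortho position para to the 3-methoxy group and not to the crowded position between the two oxygen substituents; no stereocentre is formed.

Step 3
Reactants: 5 methyl 2,2-dimethoxyacetate; 6 acetyl chloride
Product: 7 methyl 2-chloro-2-methoxyacetate (racemic)
Conditions: AcCl, I2 (catalytic), neat, 55 °C; distillation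
Reagents that add atoms: acetyl chloride (6), CC(Cl)=O
Why: Cleavage of a dimethyl acetal by an acyl chloride (one methoxy group leaves as methyl acetate and chloride captures the oxocarbenium ion) is the standard preparation of α-chloro ethers; the new stereocentre is racemic and is used as such.

Step 4
Reactants: 4 2-allyl-4,5-dimethoxyphenol; 7 methyl 2-chloro-2-methoxyacetate
Product: 8 methyl 2-(2-allyl-4,5-dimethoxyphenoxy)-2-methoxyacetate (racemic)
Conditions: NaH, THF, 0 °C; then 7, 0 °C to rt
Reagents that add atoms: methyl 2-chloro-2-methoxyacetate (7), COC(Cl)C(=O)OC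
Why: O-alkylation of the sodium phenoxide by the very reactive α-chloro ether (Williamson-type substitution at the acetal carbon) should give the mixed aryl methyl acetal, whose stereocentre is racemic and is erased on enolisation in step 6.

Step 5
Reactants: 9 (R)-4-benzyl-1,3-oxazolidin-2-one; 10 acryloyl chloride
Product: 11 (R)-3-acryloyl-4-benzyl-1,3-oxazolidin-2-one
Conditions: MeMgBr, THF, 0 °C; then acryloyl chloride, −78 to 0 °C
Reagents that add atoms: acryloyl chloride (10), C=CC(Cl)=O
Why: N-acylation of the bromomagnesium salt of the oxazolidinone by the acid chloride should give the acrylimide, the magnesium salt being less prone than the lithium salt to start anionic polymerisation; the stereocentre of the auxiliary is untouched.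

Step 6
Reactants: 8 methyl 2-(2-allyl-4,5-dimethoxyphenoxy)-2-methoxyacetate; 11 (R)-3-acryloyl-4-benzyl-1,3-oxazolidin-2-one; 2 allyl bromide
Product: 13 methyl (2R,4R)-2-(2-allyl-4,5-dimethoxyphenoxy)-4-{[(4R)-4-benzyl-2-oxo-1,3-oxazolidin-3-yl]carbonyl}-2-methoxyhept-6-enoate, via lithium Z-enolate of the Michael adduct 12 (not isolated)
Conditions: LiN(iPr)2, THF, −78 °C; 11, −78 °C; then allyl bromide, DMPU, −78 to −10 °C; chromatographic separation of the two ketal epimers
Reagents that add atoms: (R)-3-acryloyl-4-benzyl-1,3-oxazolidin-2-one (11), C=CC(=O)N1C(=O)OC[C@H]1Cc1ccccc1; allyl bromide (2), C=CCBr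
Why: Michael addition of the lithium enolate of 8 to the s-cis acrylimide forms the C4–C5 bond and gives the lithium-chelated Z enolate 12, which is allylated from the face opposite the benzyl group (Evans-type alkylation of an enolate generated by conjugate addition) to set the allyl-bearing centre, the future C6, as R, whereas the quaternary ketal carbon is not expected to be controlled, so that the 2R epimer is obtained by chromatographic separation of the two diastereomers and its identity is confirmed by NOE after ring closure.

Step 7
Reactants: 13 methyl (2R,4R)-2-(2-allyl-4,5-dimethoxyphenoxy)-4-{[(4R)-4-benzyl-2-oxo-1,3-oxazolidin-3-yl]carbonyl}-2-methoxyhept-6-enoate; 14 methyltriphenylphosphonium bromide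
Product: 16 (4R,6R)-6-allyl-4-(2-allyl-4,5-dimethoxyphenoxy)-3,4-dimethoxycyclohex-2-en-1-one, via acyl-stabilised ylide 15 (not isolated)
Conditions: Ph3PCH3Br, KN(SiMe3)2, THF, 0 °C; then 13, −78 to 0 °C; aqueous NaHCO3 wash and solvent change; PhMe, 110 °C
Reagents that add atoms: methyltriphenylphosphonium bromide (14), C[P+](c1ccccc1)(c1ccccc1)c1ccccc1.[Br-]
Why: Ph3P=CH2 attacks the exocyclic imide carbonyl, the oxazolidinone anion leaves and deprotonates the acylphosphonium ion, which gives the acyl-stabilised ylide 15 with the ylide carbon as C2. On heating, C2 adds to the carbonyl carbon of the C3 methyl ester, the betaine closes to an oxaphosphetane and Ph3PO is lost, so that the C2=C3 double bond forms with the ester methoxy group left on C3; this is an intramolecular Wittig olefination of an ester carbonyl, the reaction type by which ester-tethered stabilised ylides give tetronates and other cyclic enol ethers. The six-membered ring closes in a 6-exo-trig mode, helped by the fully substituted C4 in the tether. No stereocentre is created: C4 is quaternary and C6 is carried over from 13, since the stabilised ylide is too weak a base to enolise the ketone and no other base is present in the thermal stage. The step needs acyl substitution at the imide and not at the ester or the ring carbonyl of the auxiliary, which the higher electrophilicity of the exocyclic imide carbonyl and the shielding of the ester by the quaternary C4 should secure at −78 °C, and it needs olefination and not C-acylation with loss of methoxide, which the poor leaving-group ability of methoxide against formation of the P–O bond should secure, while the two oxygen atoms on C4 make the ester carbonyl electrophilic enough for the weakly nucleophilic ylide.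

**Compound list**

1 | 3,4-dimethoxyphenol | COc1ccc(O)cc1OC | starting material
2 | allyl bromide (3-bromoprop-1-ene) | C=CCBr | starting material
3 | 4-(allyloxy)-1,2-dimethoxybenzene | C=CCOc1ccc(OC)c(OC)c1 | intermediate
4 | 2-allyl-4,5-dimethoxyphenol | C=CCc1cc(OC)c(OC)cc1O | intermediate
5 | methyl 2,2-dimethoxyacetate | COC(OC)C(=O)OC | starting material
6 | acetyl chloride | CC(Cl)=O | starting material
7 | methyl 2-chloro-2-methoxyacetate (racemic) | COC(Cl)C(=O)OC | intermediate
8 | methyl 2-(2-allyl-4,5-dimethoxyphenoxy)-2-methoxyacetate (racemic) | C=CCc1cc(OC)c(OC)cc1OC(OC)C(=O)OC | intermediate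
9 | (R)-4-benzyl-1,3-oxazolidin-2-one | O=C1OC[C@@H](Cc2ccccc2)N1 | starting material
10 | acryloyl chloride | C=CC(Cl)=O | starting material
11 | (R)-3-acryloyl-4-benzyl-1,3-oxazolidin-2-one | C=CC(=O)N1C(=O)OC[C@H]1Cc1ccccc1 | intermediate
12 | lithium Z-enolate of methyl 2-(2-allyl-4,5-dimethoxyphenoxy)-5-[(4R)-4-benzyl-2-oxo-1,3-oxazolidin-3-yl]-2-methoxy-5-oxopentanoate (2R epimer drawn; formed together with the 2S epimer) | C=CCc1cc(OC)c(OC)cc1O[C@](C(=O)OC)(OC)C/C=C(\O[Li])N1C(=O)OC[C@H]1Cc1ccccc1 | intermediate (not isolated)
13 | methyl (2R,4R)-2-(2-allyl-4,5-dimethoxyphenoxy)-4-{[(4R)-4-benzyl-2-oxo-1,3-oxazolidin-3-yl]carbonyl}-2-methoxyhept-6-enoate | C=CCc1cc(OC)c(OC)cc1O[C@](C(=O)OC)(OC)C[C@@H](CC=C)C(=O)N1C(=O)OC[C@H]1Cc1ccccc1 | intermediate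
14 | methyltriphenylphosphonium bromide | C[P+](c1ccccc1)(c1ccccc1)c1ccccc1.[Br-] | starting material
15 | methyl (2R,4R)-2-(2-allyl-4,5-dimethoxyphenoxy)-2-methoxy-4-[(triphenyl-λ5-phosphanylidene)acetyl]hept-6-enoate | C=CCc1cc(OC)c(OC)cc1O[C@](C(=O)OC)(OC)C[C@@H](CC=C)C(=O)C=P(c1ccccc1)(c1ccccc1)c1ccccc1 | intermediate (not isolated)
16 | (4R,6R)-6-allyl-4-(2-allyl-4,5-dimethoxyphenoxy)-3,4-dimethoxycyclohex-2-en-1-one | C=CCc1cc(OC)c(OC)cc1O[C@]1(OC)C[C@@H](CC=C)C(=O)C=C1OC | target

**Step count and risks**

Total step count: 7. Longest linear sequence: 5 steps (steps 1, 2, 4, 6, 7, from 3,4-dimethoxyphenol).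

Steps most likely to fail:

1. Step 7. The methylene ylide may attack the ring carbonyl of the auxiliary or the ester, or enolise the imide, instead of substituting at the exocyclic carbonyl. The acyl-stabilised ylide may also add too slowly to the ester carbonyl, or the betaine may collapse by loss of methoxide (C-acylation) instead of Ph3PO. Fallback: the same C2–C3 bond is formed by a Claisen condensation and the enol ether is made afterwards. From 13, LiSEt (THF, 0 °C) should give the thioester methyl (2R,4R)-2-(2-allyl-4,5-dimethoxyphenoxy)-4-[(ethylsulfanyl)carbonyl]-2-methoxyhept-6-enoate F1. Me2CuLi (Et2O, −78 °C) should convert it into the methyl ketone methyl (2R,4R)-4-acetyl-2-(2-allyl-4,5-dimethoxyphenoxy)-2-methoxyhept-6-enoate F2. LiN(SiMe3)2 (THF, −78 to 0 °C) should form the kinetic methyl enolate, which attacks the C3 ester and gives (4R,6R)-6-allyl-4-(2-allyl-4,5-dimethoxyphenoxy)-4-methoxycyclohexane-1,3-dione F3. O-methylation with Me3SiCHN2 (MeOH, PhMe) then returns to 16 after the regioisomeric enol ether has been removed by chromatography.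

2. Step 6. The acrylimide may oligomerise anionically, the lithium imide enolate may be allylated incompletely or with eroded enolate geometry, and the two ketal epimers may be hard to separate. Fallback: the two C–C bond formations are decoupled. From 8 and 11, the conjugate addition is run as before but quenched with AcOH at −78 °C, which should give methyl 2-(2-allyl-4,5-dimethoxyphenoxy)-5-[(4R)-4-benzyl-2-oxo-1,3-oxazolidin-3-yl]-2-methoxy-5-oxopentanoate F4 as both ketal epimers. Deprotonation with NaN(SiMe3)2 (THF, −78 °C) then gives the sodium Z enolate by ordinary imide enolisation, and allyl iodide returns to 13 after chromatography.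

3. Step 5. Acryloyl chloride or the acrylimide may polymerise under the basic acylation conditions. Fallback: the double bond is introduced after the acylation. From 9, n-BuLi (THF, −78 °C) and 3-chloropropanoyl chloride should give (R)-4-benzyl-3-(3-chloropropanoyl)-1,3-oxazolidin-2-one F5, and elimination of HCl with Et3N (CH2Cl2, rt) returns to 11.

Further compounds
F1 | step 7 | methyl (2R,4R)-2-(2-allyl-4,5-dimethoxyphenoxy)-4-[(ethylsulfanyl)carbonyl]-2-methoxyhept-6-enoate | C=CCc1cc(OC)c(OC)cc1O[C@](C(=O)OC)(OC)C[C@@H](CC=C)C(=O)SCC
F2 | step 7 | methyl (2R,4R)-4-acetyl-2-(2-allyl-4,5-dimethoxyphenoxy)-2-methoxyhept-6-enoate | C=CCc1cc(OC)c(OC)cc1O[C@](C(=O)OC)(OC)C[C@@H](CC=C)C(C)=O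
F3 | step 7 | (4R,6R)-6-allyl-4-(2-allyl-4,5-dimethoxyphenoxy)-4-methoxycyclohexane-1,3-dione | C=CCc1cc(OC)c(OC)cc1O[C@]1(OC)C[C@@H](CC=C)C(=O)CC1=O
F4 | step 6 | methyl 2-(2-allyl-4,5-dimethoxyphenoxy)-5-[(4R)-4-benzyl-2-oxo-1,3-oxazolidin-3-yl]-2-methoxy-5-oxopentanoate (both epimers at C2) | C=CCc1cc(OC)c(OC)cc1OC(C(=O)OC)(OC)CCC(=O)N1C(=O)OC[C@H]1Cc1ccccc1
F5 | step 5 | (R)-4-benzyl-3-(3-chloropropanoyl)-1,3-oxazolidin-2-one | ClCCC(=O)N1C(=O)OC[C@H]1Cc1ccccc1
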